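The chromanone is disconnected at O1–C8a and C4–C4a, two adjacent bonds of ring A that sit between the C5 oxygen and the C8 carbon substituent. A C4a–C8a aryne, freed from an ortho-silylaryl triflate, should insert into commercial ethyl (S)-3-hydroxy-3-phenylpropanoate: the hydroxyl oxygen bonds to C8a, the ester carbon to C4a, and ring C closes in a single operation with the C2 stereocentre carried in unchanged. The aryne precursor is a pentasubstituted benzene with benzyl ethers at C5 and C7, a silyl-protected hydroxymethyl group at C8, SiMe3 at C4a and OTf at C8a. The C8 hydroxymethyl group then alkylates C3 of a separately made pyranone, and hydrogenolysis finishes.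

Key step: step 8

Remark: flavanone numbering (O1, C2, C3, C4, C4a, C5 to C8, C8a; ring A = benzo ring, ring C = oxygen heterocycle) is used for ring A from the first intermediate onward; the target SMILES encodes 2S, and the S hydroxy ester delivers 2S because the CIP order O > phenyl > CH2 > H is the same before and after the key step.

Step 1
Reactants: 1 2,4,6-trihydroxybenzaldehyde
Product: 2 2,4-bis(benzyloxy)-6-hydroxybenzaldehyde
Conditions: BnBr (2.05 equiv), K2CO3, DMF, 0 °C to rt
Reagents that add atoms: benzyl bromide, BrCc1ccccc1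
Why: Williamson etherification in which the para hydroxyl and one ortho hydroxyl are alkylated while the remaining ortho hydroxyl, hydrogen-bonded to the formyl oxygen, is the least nucleophilic and stays free (the two ortho hydroxyls are equivalent by symmetry).

Step 2
Reactants: 2 2,4-bis(benzyloxy)-6-hydroxybenzaldehyde
Product: 3 3,5-bis(benzyloxy)-2-formylphenyl N,N-diethylcarbamate
Conditions: ClC(O)NEt2, K2CO3, MeCN, reflux
Reagents that add atoms: N,N-diethylcarbamoyl chloride, CCN(CC)C(Cl)=O
Why: O-carbamoylation of the phenol; the fully N-substituted carbamate has no N–H that could add to the neighbouring aldehyde and is the strongest oxygen-based director for the later ortho-lithiation.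

Step 3
Reactants: 3 3,5-bis(benzyloxy)-2-formylphenyl N,N-diethylcarbamate
Product: 4 3,5-bis(benzyloxy)-2-(hydroxymethyl)phenyl N,N-diethylcarbamate
Conditions: NaBH4, THF/MeOH, 0 °C
Reagents that add atoms: none
Why: Borohydride reduction of the aryl aldehyde; the tertiary carbamate is inert to NaBH4 and too poor an acyl donor to migrate to the new alkoxide at 0 °C.

Step 4
Reactants: 4 3,5-bis(benzyloxy)-2-(hydroxymethyl)phenyl N,N-diethylcarbamate
Product: 5 3,5-bis(benzyloxy)-2-[(triisopropylsilyloxy)methyl]phenyl N,N-diethylcarbamate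
Conditions: TIPSCl, imidazole, DMF, rt
Reagents that add atoms: triisopropylsilyl chloride, CC(C)[Si](Cl)(C(C)C)C(C)C
Why: Silyl ether formation at the primary benzylic alcohol; the triisopropylsilyl group is chosen because it must survive s-BuLi, LiAlH4 and the fluoride of the aryne step, where a liberated alkoxide would itself add to the aryne.

Step 5
Reactants: 5 3,5-bis(benzyloxy)-2-[(triisopropylsilyloxy)methyl]phenyl N,N-diethylcarbamate
Product: 7 3,5-bis(benzyloxy)-2-[(triisopropylsilyloxy)methyl]-6-(trimethylsilyl)phenyl N,N-diethylcarbamate, via aryllithium 6 (not isolated)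
Conditions: s-BuLi, TMEDA, THF, −78 °C; then TMSCl, −78 °C to rt
Reagents that add atoms: chlorotrimethylsilane, C[Si](C)(C)Cl
Why: Directed ortho-metalation removes the one ring hydrogen flanked by the carbamate and a benzyloxy group (the future C4a) under cooperative direction, and the aryllithium is silylated at −78 °C before an anionic Fries shift of the carbamoyl group can set in.

Step 6
Reactants: 7 3,5-bis(benzyloxy)-2-[(triisopropylsilyloxy)methyl]-6-(trimethylsilyl)phenyl N,N-diethylcarbamate
Product: 8 3,5-bis(benzyloxy)-2-[(triisopropylsilyloxy)methyl]-6-(trimethylsilyl)phenol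
Conditions: LiAlH4, THF, 0 °C to 50 °C
Reagents that add atoms: none
Why: Hydride reduction of the aryl carbamate releases the phenol and takes the carbamoyl carbon on to an N-methyl group, while silyl ethers, benzyl ethers and the aryl–silicon bond are inert to LiAlH4 at this temperature.

Step 7
Reactants: 8 3,5-bis(benzyloxy)-2-[(triisopropylsilyloxy)methyl]-6-(trimethylsilyl)phenol
Product: 9 3,5-bis(benzyloxy)-2-[(triisopropylsilyloxy)methyl]-6-(trimethylsilyl)phenyl trifluoromethanesulfonate
Conditions: Tf2O, pyridine, CH2Cl2, 0 °C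
Reagents that add atoms: trifluoromethanesulfonic anhydride, O=S(=O)(OS(=O)(=O)C(F)(F)F)C(F)(F)F
Why: O-sulfonylation of the phenol (triflate formation) completes the ortho-silylaryl triflate, with SiMe3 on the future C4a and OTf on the future C8a.

Step 8
Reactants: 9 3,5-bis(benzyloxy)-2-[(triisopropylsilyloxy)methyl]-6-(trimethylsilyl)phenyl trifluoromethanesulfonate; 10 ethyl (S)-3-hydroxy-3-phenylpropanoate
Product: 13 (2S)-5,7-bis(benzyloxy)-2-phenyl-8-[(triisopropylsilyloxy)methyl]chroman-4-one, via aryne 11 (not isolated), via arylcesium 12 (not isolated)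
Conditions: 10 (1.5 equiv), CsF (4 equiv), THF, 65 °C
Reagents that add atoms: none
Why: Proposed new method: fluoride removes the SiMe3 group of 9 with loss of triflate to give aryne 11, the oxygen of 10 (as its cesium alkoxide or fluoride-bound hydroxyl) adds at C8a, and the C4a carbanion 12 attacks the ester carbonyl and expels ethoxide, so that O1–C8a and C4–C4a form in one flask. The closest known reaction types are the CsF-mediated insertion–annulation of arynes with salicylates to xanthones and, for the ring-closing half, the Parham cyclisation of ortho-metalated aryloxypropanoates; an aliphatic β-hydroxy ester has not been shown as the partner. Ring C closes by 6-exo-trig attack of the aryl anion on the ester carbonyl. No stereocentre is created: C2 is the carbinol carbon of 10, whose C–O and C–H bonds are not touched, so the S configuration is retained. The step needs O-attack at C8a and not at C4a, which the C5 benzyloxy group secures by stabilising negative charge at the adjacent C4a (as in 3-alkoxyarynes), while each aryne carbon carries one ortho substituent so that sterics are roughly balanced. It also needs acylation to outrun protonation of the anion, which is favoured by THF as a solvent without acidic C–H bonds, by excess CsF binding the hydroxyl proton as CsHF2, and by the six-membered transition state.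

Step 9
Reactants: 13 (2S)-5,7-bis(benzyloxy)-2-phenyl-8-[(triisopropylsilyloxy)methyl]chroman-4-one
Product: 14 (2S)-5,7-bis(benzyloxy)-8-(hydroxymethyl)-2-phenylchroman-4-one
Conditions: HF·pyridine, pyridine, THF, 0 °C to rt
Reagents that add atoms: none
Why: Fluoride-mediated desilylation under buffered acidic conditions removes the primary silyl ether without the basic medium that could open ring C by β-elimination of the C8a phenoxide and erode C2.

Step 10
Reactants: 15 3-pentanone; 16 malonyl dichloride
Product: 17 6-ethyl-4-hydroxy-5-methyl-2H-pyran-2-one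
Conditions: neat, 15 in excess, rt, 2–3 d
Reagents that add atoms: none
Why: Known condensation of an enolisable ketone with malonyl dichloride, in which C-acylation of the ketone enol followed by O-acylation by the second acid chloride closes the 4-hydroxy-2-pyranone.

Step 11
Reactants: 14 (2S)-5,7-bis(benzyloxy)-8-(hydroxymethyl)-2-phenylchroman-4-one; 17 6-ethyl-4-hydroxy-5-methyl-2H-pyran-2-one
Product: 18 3-{[(2S)-5,7-bis(benzyloxy)-4-oxo-2-phenylchroman-8-yl]methyl}-6-ethyl-4-hydroxy-5-methyl-2H-pyran-2-one
Conditions: 17 (3 equiv), TsOH·H2O (10 mol %), 1,2-dichloroethane, 60 °C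
Reagents that add atoms: none
Why: Acid-catalysed dehydrative Friedel–Crafts-type benzylation in which the benzylic alcohol ionises to a cation stabilised by the oxygens at C7 and C8a (ortho) and C5 (para) and is captured by C3 of the 4-hydroxy-2-pyranone, its only free nucleophilic carbon, with any O-alkylation reversible under acid and C2 not involved.

Step 12
Reactants: 18 3-{[(2S)-5,7-bis(benzyloxy)-4-oxo-2-phenylchroman-8-yl]methyl}-6-ethyl-4-hydroxy-5-methyl-2H-pyran-2-one
Product: 19 3-{[(2S)-5,7-dihydroxy-4-oxo-2-phenyl-3,4-dihydro-2H-chromen-8-yl]methyl}-6-ethyl-4-hydroxy-5-methyl-2H-pyran-2-one (target)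
Conditions: H2 (1 atm), 10% Pd/C, EtOAc, rt, stopped once both benzyl groups are gone
Reagents that add atoms: none
Why: Catalytic hydrogenolysis of the two aryl benzyl ethers, the usual end of a flavanone synthesis, which should be faster than reduction of the tetrasubstituted pyranone double bond, of the aryl ketone or of the cyclic benzylic C2–O1 bond.

Compound list
1 | 2,4,6-trihydroxybenzaldehyde | O=Cc1c(O)cc(O)cc1O | starting material
2 | 2,4-bis(benzyloxy)-6-hydroxybenzaldehyde | O=Cc1c(O)cc(OCc2ccccc2)cc1OCc1ccccc1 | intermediate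
3 | 3,5-bis(benzyloxy)-2-formylphenyl N,N-diethylcarbamate | CCN(CC)C(=O)Oc1cc(OCc2ccccc2)cc(OCc2ccccc2)c1C=O | intermediate
4 | 3,5-bis(benzyloxy)-2-(hydroxymethyl)phenyl N,N-diethylcarbamate | CCN(CC)C(=O)Oc1cc(OCc2ccccc2)cc(OCc2ccccc2)c1CO | intermediate
5 | 3,5-bis(benzyloxy)-2-[(triisopropylsilyloxy)methyl]phenyl N,N-diethylcarbamate | CCN(CC)C(=O)Oc1cc(OCc2ccccc2)cc(OCc2ccccc2)c1CO[Si](C(C)C)(C(C)C)C(C)C | intermediate
6 | 3,5-bis(benzyloxy)-2-lithio-6-[(triisopropylsilyloxy)methyl]phenyl N,N-diethylcarbamate (aryllithium) | CCN(CC)C(=O)Oc1c([Li])c(OCc2ccccc2)cc(OCc2ccccc2)c1CO[Si](C(C)C)(C(C)C)C(C)C | intermediate (not isolated)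
7 | 3,5-bis(benzyloxy)-2-[(triisopropylsilyloxy)methyl]-6-(trimethylsilyl)phenyl N,N-diethylcarbamate | CCN(CC)C(=O)Oc1c([Si](C)(C)C)c(OCc2ccccc2)cc(OCc2ccccc2)c1CO[Si](C(C)C)(C(C)C)C(C)C | intermediate
8 | 3,5-bis(benzyloxy)-2-[(triisopropylsilyloxy)methyl]-6-(trimethylsilyl)phenol | Oc1c([Si](C)(C)C)c(OCc2ccccc2)cc(OCc2ccccc2)c1CO[Si](C(C)C)(C(C)C)C(C)C | intermediate
9 | 3,5-bis(benzyloxy)-2-[(triisopropylsilyloxy)methyl]-6-(trimethylsilyl)phenyl trifluoromethanesulfonate | C[Si](C)(C)c1c(OCc2ccccc2)cc(OCc2ccccc2)c(CO[Si](C(C)C)(C(C)C)C(C)C)c1OS(=O)(=O)C(F)(F)F | intermediate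
10 | ethyl (S)-3-hydroxy-3-phenylpropanoate | CCOC(=O)C[C@H](O)c1ccccc1 | starting material
11 | 3,5-bis(benzyloxy)-6-[(triisopropylsilyloxy)methyl]-1,2-didehydrobenzene (C4a–C8a aryne) | C1#CC(CO[Si](C(C)C)(C(C)C)C(C)C)=C(OCc2ccccc2)C=C1OCc1ccccc1 | intermediate (not isolated)
12 | ethyl (3S)-3-{3,5-bis(benzyloxy)-2-cesio-6-[(triisopropylsilyloxy)methyl]phenoxy}-3-phenylpropanoate (C4a aryl anion as its cesium species) | CCOC(=O)C[C@H](Oc1c([Cs])c(OCc2ccccc2)cc(OCc2ccccc2)c1CO[Si](C(C)C)(C(C)C)C(C)C)c1ccccc1 | intermediate (not isolated)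
13 | (2S)-5,7-bis(benzyloxy)-2-phenyl-8-[(triisopropylsilyloxy)methyl]chroman-4-one | CC(C)[Si](OCc1c(OCc2ccccc2)cc(OCc2ccccc2)c2c1O[C@H](c1ccccc1)CC2=O)(C(C)C)C(C)C | intermediate
14 | (2S)-5,7-bis(benzyloxy)-8-(hydroxymethyl)-2-phenylchroman-4-one | OCc1c(OCc2ccccc2)cc(OCc2ccccc2)c2c1O[C@H](c1ccccc1)CC2=O | intermediate
15 | 3-pentanone | CCC(=O)CC | starting material
16 | malonyl dichloride | O=C(Cl)CC(Cl)=O | starting material
17 | 6-ethyl-4-hydroxy-5-methyl-2H-pyran-2-one | CCc1oc(=O)cc(O)c1C | intermediate
18 | 3-{[(2S)-5,7-bis(benzyloxy)-4-oxo-2-phenylchroman-8-yl]methyl}-6-ethyl-4-hydroxy-5-methyl-2H-pyran-2-one | CCc1oc(=O)c(Cc2c(OCc3ccccc3)cc(OCc3ccccc3)c3c2O[C@H](c2ccccc2)CC3=O)c(O)c1C | intermediate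
19 | 3-{[(2S)-5,7-dihydroxy-4-oxo-2-phenyl-3,4-dihydro-2H-chromen-8-yl]methyl}-6-ethyl-4-hydroxy-5-methyl-2H-pyran-2-one | CCc1oc(=O)c(Cc2c(O)cc(O)c3c2O[C@H](c2ccccc2)CC3=O)c(O)c1C | target

Total step count: 12. Longest linear sequence: 11 steps (steps 1 to 9, 11 and 12, from 1); step 10 is a one-step side branch.

Steps most likely to fail

Step 8 (proposed new method). Four processes could defeat it:
- The C4a anion could be protonated (by the hydroxyl proton, HF or another molecule of 10) before it reaches the ester.
- The anion could remove a proton from C3, after which β-elimination of the aryloxide would give cinnamate.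
- Fluoride could enolise the product and open ring C reversibly, eroding C2.
- The oxygen could add at C4a instead of C8a.

The fallback makes the two bonds one after the other with known reactions. It sets out from 9 and 10. Aryne O–H insertion under conditions established for aliphatic alcohols (KF, 18-crown-6, THF, rt, 10 in excess) should give ethyl (3S)-3-{3,5-bis(benzyloxy)-2-[(triisopropylsilyloxy)methyl]phenoxy}-3-phenylpropanoate F1, again without touching the carbinol C–O bond. Ester cleavage with Me3SnOH in 1,2-dichloroethane at 80 °C, chosen to avoid base-induced β-elimination, should give (3S)-3-{3,5-bis(benzyloxy)-2-[(triisopropylsilyloxy)methyl]phenoxy}-3-phenylpropanoic acid F2. Intramolecular Friedel–Crafts acylation promoted by TFAA in CH2Cl2 at 0 °C should then close C4–C4a at the only free position ortho to the ether oxygen of the electron-rich ring, and the route is rejoined at 13.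

Step 11. Ionisation of the benzylic alcohol may be slow because the C4 carbonyl draws on the same three ring oxygens. The cation may instead alkylate C6 of a second flavanone molecule and give oligomers. Prolonged acid and heat may start ring-opening of ring C. The fallback changes the bond-forming logic from cation capture to condensation and reduction and sets out from 14. Oxidation with MnO2 in CH2Cl2 should give (2S)-5,7-bis(benzyloxy)-4-oxo-2-phenylchroman-8-carbaldehyde F3. Knoevenagel condensation of F3 with 17 (L-proline, CH2Cl2, rt) in the presence of Hantzsch ester (diethyl 2,6-dimethyl-1,4-dihydropyridine-3,5-dicarboxylate) should form 3-{[(2S)-5,7-bis(benzyloxy)-4-oxo-2-phenylchroman-8-yl]methylidene}-6-ethyl-5-methyl-2H-pyran-2,4(3H)-dione F4 (not isolated, alkene geometry not defined). Conjugate hydride transfer from the dihydropyridine reduces it in the same flask, which returns to the route at 18.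

Step 12. Hydrogenation may not stop at debenzylation: the pyranone C5=C6 bond may be saturated, the benzylic C2–O1 bond may be hydrogenolysed to a dihydrochalcone, or the C4 ketone may be reduced. The fallback replaces reduction by Lewis-acid dealkylation and sets out from 18. BCl3 with pentamethylbenzene as benzyl-cation scavenger in CH2Cl2 at −78 °C should cleave both aryl benzyl ethers and give 19 directly; no new compound arises (F0).

Further compounds
F1 | step 8 | ethyl (3S)-3-{3,5-bis(benzyloxy)-2-[(triisopropylsilyloxy)methyl]phenoxy}-3-phenylpropanoate | CCOC(=O)C[C@H](Oc1cc(OCc2ccccc2)cc(OCc2ccccc2)c1CO[Si](C(C)C)(C(C)C)C(C)C)c1ccccc1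
F2 | step 8 | (3S)-3-{3,5-bis(benzyloxy)-2-[(triisopropylsilyloxy)methyl]phenoxy}-3-phenylpropanoic acid | OC(=O)C[C@H](Oc1cc(OCc2ccccc2)cc(OCc2ccccc2)c1CO[Si](C(C)C)(C(C)C)C(C)C)c1ccccc1
F3 | step 11 | (2S)-5,7-bis(benzyloxy)-4-oxo-2-phenylchroman-8-carbaldehyde | O=Cc1c(OCc2ccccc2)cc(OCc2ccccc2)c2c1O[C@H](c1ccccc1)CC2=O
F4 | step 11 | 3-{[(2S)-5,7-bis(benzyloxy)-4-oxo-2-phenylchroman-8-yl]methylidene}-6-ethyl-5-methyl-2H-pyran-2,4(3H)-dione | CCC1=C(C)C(=O)C(=Cc2c(OCc3ccccc3)cc(OCc3ccccc3)c3c2O[C@H](c2ccccc2)CC3=O)C(=O)O1
F0 | step 12 | none | none
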